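(All constants are those of an exercise; what happens was integrated by code.)

**The leftover.** I took the leftover solid partner in this flask for a feed pump, and I asked first how long it ran.

starting material 0.30 M; solid partner 1.05 equiv; time 6.0 h

* the target standing at 6.0 h, as a percentage of the starting material charged
* concentration of fresh partner in solution at 1.5 h, in percent of saturation
* the change that raises the amount of target at 6.0 h, in percent of the starting material charged most ("none" if none brings more than 2 percentage points) (west / south-west / none)
* amount of target at 6.0 h, in percent of the starting material charged, after west

- in percentages every species weighs as the starting material in it: one homo product counts as two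
- where a step has two of a species, its rate is k times that concentration squared, and two are used at each turn
- as a solid, counted per litre of solution: solid partner
- at the start none of the solid partner is in solution
- run time (flask): 6.0 h

- west: doubling the solubility in step 5, all else as stated
- south-west: doubling the dissolution coefficient of step 5, all else as stated

    starting material ⇌ open intermediate (K1 = 0.32, k1 = 0.014 s⁻¹)
    fresh partner → second intermediate (k2 = 8.5 × 10⁻⁴ s⁻¹)
    open intermediate + second intermediate → target (k3 = 0.0061 L mol⁻¹ s⁻¹)
    2 open intermediate → homo product (k4 = 0.0020 L mol⁻¹ s⁻¹)
    solid partner ⇌ fresh partner, rate k5*(cs5 - [fresh partner]) while solid is left; crystals form when [fresh partner] > cs5 (cs5 = 0.10 M, k5 = 2.9 × 10⁻⁴ s⁻¹)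

**Which numbers count.** Starting material and open intermediate relaxed into each other with a half-life of 0.200 min, far less than the run of 6.0 h, so I kept their equilibrium and let the rate constant go. Fresh partner had a half-life of 0.23 h against conversion, shorter than the run, so I froze it in a pseudo-steady state, where dissolving balanced conversion. The feed through that frozen level, counted per litre, then depended on the solubility, the dissolution coefficient and the conversion constant. An error in the solubility passed into it whole, one in the dissolution coefficient by a factor of 0.746, and one in the conversion constant by 0.254. The constants for target and homo product stood outside the feed.

**The number.** I reckoned frozen fresh partner at 25.4% of saturation. The feed, the fraction of the charge passing through fresh partner per hour, came to 0.259 h⁻¹. At that feed I reckoned a life of 4.05 h for 1.05 equiv of solid, shorter than the run. Doubling the solubility gave a feed of 0.519 h⁻¹, and doubling the dissolution coefficient gave 0.414 h⁻¹, less than the first, so I ranked west first. I did not reckon the split between target and homo product by hand, so my reckoning stopped short of the two yields.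

**The result.** The forecast gave 63%, 25.4%, west and 71.5%, on the ground that “Doubling the solubility doubles the feed”. The flask gave 63.1% of target, fresh partner at 25.4% of saturation, west as the best change with a gain of 8.3 percentage points against 6.5 points for south-west, and 71.4% after west.

**Smaller charge.** In this flask the feed left 26.0% of the solid at 3.00 h, and the reading was 23.8%. In the neighbouring flask, with 0.260 equiv of solid partner as limiting reagent, the same feed gave a reckoned pump life of 1.00 h, and the target could not pass the 0.260 equiv charged. At 6.00 h that flask held 23.0% of starting material, 44.4% of homo product and 25.3% of target.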